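The γ-lactone ring (O–C6–C7–C11–C12, germacrane numbering) is closed through C7–C11. C7 lies between the lactone oxygen on C6 and the ester oxygen on C8, and C11 is syn to both. A trans-7,8-epoxide whose C6 oxygen carries a diethylphosphonoacetyl group maps onto this triad. The phosphonate carbanion (C11) opens the epoxide at C7 in a 5-exo SN2 reaction; this closes the cis-fused lactone, sets C7 and frees the C8 hydroxyl. Horner–Wadsworth–Emmons reaction with formaldehyde in the same flask then leaves the C11=C13 methylene. The ten-membered ring is closed later by a Nozaki–Hiyama–Kishi reaction.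

Key step: step 10

Remark: the target is read as (1R,3S,6S,7R,8R,10R) with a 4Z alkene (C14 = methyl on C10, C15 = methyl on C4), i.e. the lactone is cis-fused (H6/H7 cis) and O8 lies on the side of C11; CIP labels of intermediates change with substituent priority, not with geometry.

Step 1
Reactants: 1 3-bromo-1-(trimethylsilyl)prop-1-yne; 2 ethynylmagnesium bromide
Product: 3 trimethyl(penta-1,4-diyn-1-yl)silane
Conditions: CuCl (5 mol %), THF, 0 °C to rt
Reagents that add atoms: none
Why: Copper-catalysed SN2 coupling of an alkynyl Grignard reagent with a propargylic bromide (skipped-diyne synthesis) joins C7–C8–C9 to C10≡C1; no stereocenter is formed.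

Step 2
Reactants: 3 trimethyl(penta-1,4-diyn-1-yl)silane
Product: 6 (3E)-4-methyl-7-(trimethylsilyl)hept-3-en-6-yn-1-ol, via alkenyl(dimethyl)alane 4 (not isolated), via lithium alkenylalanate 5 (not isolated)
Conditions: AlMe3, Cp2ZrCl2 (20 mol %), CH2Cl2, 0 °C to rt; n-BuLi, THF/hexane, −78 °C; ethylene oxide, −78 to 0 °C; aq. HCl work-up
Reagents that add atoms: trimethylaluminium C[Al](C)C; ethylene oxide C1CO1
Why: Negishi zirconium-catalysed carboalumination adds CH3 and Al syn across the terminal alkyne (CH3 to the internal carbon C10, the silylated alkyne being inert), which fixes the E geometry of C1=C10, and the derived alanate opens ethylene oxide with retention to add C2–C3.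

Step 3
Reactants: 6 (3E)-4-methyl-7-(trimethylsilyl)hept-3-en-6-yn-1-ol
Product: 7 tert-butyl(dimethyl){[(3E)-4-methyl-7-(trimethylsilyl)hept-3-en-6-yn-1-yl]oxy}silane
Conditions: TBSCl, imidazole, DMF, rt
Reagents that add atoms: tert-butyldimethylsilyl chloride CC(C)(C)[Si](C)(C)Cl
Why: Standard silylation of the primary alcohol masks the C3 oxygen until step 12.

Step 4
Reactants: 7 tert-butyl(dimethyl){[(3E)-4-methyl-7-(trimethylsilyl)hept-3-en-6-yn-1-yl]oxy}silane
Product: 8 tert-butyl(dimethyl){[(3E)-4-methylhept-3-en-6-yn-1-yl]oxy}silane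
Conditions: K2CO3 (20 mol %), MeOH, rt
Reagents that add atoms: none
Why: Base-catalysed methanolysis cleaves the C(sp)–SiMe3 bond selectively and leaves the silyl ether intact, freeing the terminal alkyne C7–H.

Step 5
Reactants: 9 but-2-yn-1-ol
Product: 11 (2Z)-3-iodobut-2-en-1-ol, via sodium alkenylalanate chelate 10 (not isolated)
Conditions: NaAlH2(OCH2CH2OCH3)2, THF, 0 °C to rt; EtOAc; I2, THF, −78 to 0 °C; aq. work-up
Reagents that add atoms: iodine II
Why: Hydroxyl-directed trans-hydroalumination of the propargylic alcohol places aluminium on the distal carbon (C4) in a five-membered chelate, and iodinolysis with retention gives the Z iodoalkene (iodine cis to the carbinol carbon).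

Step 6
Reactants: 11 (2Z)-3-iodobut-2-en-1-ol
Product: 12 (2Z)-3-iodobut-2-enal
Conditions: MnO2 (activated), CH2Cl2, rt, dark
Reagents that add atoms: none
Why: Chemoselective MnO2 oxidation of the allylic alcohol should give the enal without Z/E isomerisation; it is used at once.

Step 7
Reactants: 8 tert-butyl(dimethyl){[(3E)-4-methylhept-3-en-6-yn-1-yl]oxy}silane; 12 (2Z)-3-iodobut-2-enal
Product: 15 (2Z,4S,5E,8E)-11-{[tert-butyl(dimethyl)silyl]oxy}-2-iodo-8-methylundeca-2,5,8-trien-4-ol, via alkenyl(dicyclohexyl)borane 13 (not isolated), via alkenyl(methyl)zinc 14 (not isolated)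
Conditions: Cy2BH, toluene, 0 °C to rt; ZnMe2, −78 °C; (2S)-(−)-3-exo-morpholinoisoborneol (5 mol %), then 12, −10 °C; aq. work-up
Reagents that add atoms: none
Why: Syn hydroboration of the terminal alkyne gives the E-alkenylborane, boron–zinc exchange the alkenylzinc, and the zinc aminoalkoxide catalyst directs its 1,2-addition to the Si face of the enal (Oppolzer–Walsh asymmetric alkenylation), setting C6 as S; this center is inverted in step 9.

Step 8
Reactants: 15 (2Z,4S,5E,8E)-11-{[tert-butyl(dimethyl)silyl]oxy}-2-iodo-8-methylundeca-2,5,8-trien-4-ol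
Product: 16 (1R,2Z)-1-[(2R,3R)-3-{(2E)-5-{[tert-butyl(dimethyl)silyl]oxy}-2-methylpent-2-en-1-yl}oxiran-2-yl]-3-iodobut-2-en-1-ol
Conditions: Ti(OiPr)4 (10 mol %), D-(−)-diisopropyl tartrate (12 mol %), t-BuOOH, 4 Å molecular sieves, CH2Cl2, −20 °C
Reagents that add atoms: tert-butyl hydroperoxide CC(C)(C)OO
Why: Sharpless asymmetric epoxidation: the (S)-carbinol is the fast-reacting partner of the D-(−)-tartrate catalyst, which delivers oxygen to one face of the E-C7=C8 alkene to give the erythro (7R,8R)-epoxy alcohol; the minor (R)-carbinol reacts slowly (kinetic resolution), and the Z-iodoalkene and the non-allylic C1=C10 alkene are not touched.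

Step 9
Reactants: 16 (1R,2Z)-1-[(2R,3R)-3-{(2E)-5-{[tert-butyl(dimethyl)silyl]oxy}-2-methylpent-2-en-1-yl}oxiran-2-yl]-3-iodobut-2-en-1-ol; 17 (diethoxyphosphoryl)acetic acid
Product: 18 (1S,2Z)-1-[(2S,3R)-3-{(2E)-5-{[tert-butyl(dimethyl)silyl]oxy}-2-methylpent-2-en-1-yl}oxiran-2-yl]-3-iodobut-2-en-1-yl (diethoxyphosphoryl)acetate
Conditions: PPh3, DIAD, toluene, 0 °C to rt
Reagents that add atoms: none
Why: Mitsunobu esterification displaces the oxyphosphonium ion by SN2 with inversion at C6, giving the threo ester in which O6 and the epoxide oxygen on C7 are syn; SN2' attack is blocked by the fully substituted, iodine-bearing C4.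

Step 10
Reactants: 18 (1S,2Z)-1-[(2S,3R)-3-{(2E)-5-{[tert-butyl(dimethyl)silyl]oxy}-2-methylpent-2-en-1-yl}oxiran-2-yl]-3-iodobut-2-en-1-yl (diethoxyphosphoryl)acetate
Product: 20 (4R,5R)-4-[(1R,3E)-6-{[tert-butyl(dimethyl)silyl]oxy}-1-hydroxy-3-methylhex-3-en-1-yl]-5-[(1Z)-2-iodoprop-1-en-1-yl]-3-methylideneoxolan-2-one, via α-phosphono lactone 19 (not isolated)
Conditions: LiCl, DBU, MeCN, rt to 45 °C; then 37 % aq. HCHO, rt; aq. NH4Cl
Reagents that add atoms: formaldehyde C=O
Why: Soft enolisation (LiCl/DBU) gives the lithium phosphonoacetate enolate, whose carbon C11 attacks C7 of the lithium-activated epoxide anti to the C7–O bond; proton transfer from the more acidic phosphono lactone to the C8 alkoxide gives the phosphonate-stabilised lactone enolate of 19, which undergoes Horner–Wadsworth–Emmons olefination with formaldehyde to the C11=C13 methylene. The closest known reactions are the opening of epoxides by phosphonoacetate carbanions followed by formaldehyde olefination to α-methylene-γ-butyrolactones, and intramolecular epoxide alkylations of stabilised carbanions (epoxynitrile-type cyclisations). The lactone closes in the 5-exo-tet mode. C7 is set by SN2 inversion and so is dictated by the epoxide configuration from step 8; C8 keeps its epoxide C–O bond and C6 is untouched, so the substituents on C6 and C7 end up cis (cis-fused lactone) with O8 syn to C11. The step needs 5-exo attack at C7 and not 6-endo attack at C8, and no attack of the C8 alkoxide on the lactone; the three-atom O–C(=O) tether, lithium activation and the immediate protonation of the alkoxide should secure this.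

Step 11
Reactants: 20 (4R,5R)-4-[(1R,3E)-6-{[tert-butyl(dimethyl)silyl]oxy}-1-hydroxy-3-methylhex-3-en-1-yl]-5-[(1Z)-2-iodoprop-1-en-1-yl]-3-methylideneoxolan-2-one
Product: 21 (1R,3E)-6-{[tert-butyl(dimethyl)silyl]oxy}-1-[(2R,3R)-2-[(1Z)-2-iodoprop-1-en-1-yl]-4-methylidene-5-oxooxolan-3-yl]-3-methylhex-3-en-1-yl 2-methylprop-2-enoate
Conditions: methacrylic anhydride, Et3N, DMAP (10 mol %), CH2Cl2, 0 °C
Reagents that add atoms: methacrylic anhydride CC(=C)C(=O)OC(=O)C(C)=C
Why: DMAP-catalysed acylation of the secondary C8 hydroxyl installs the methacrylate with retention and removes the free hydroxyl that could translactonise.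

Step 12
Reactants: 21 (1R,3E)-6-{[tert-butyl(dimethyl)silyl]oxy}-1-[(2R,3R)-2-[(1Z)-2-iodoprop-1-en-1-yl]-4-methylidene-5-oxooxolan-3-yl]-3-methylhex-3-en-1-yl 2-methylprop-2-enoate
Product: 22 (1R,3E)-6-hydroxy-1-[(2R,3R)-2-[(1Z)-2-iodoprop-1-en-1-yl]-4-methylidene-5-oxooxolan-3-yl]-3-methylhex-3-en-1-yl 2-methylprop-2-enoate
Conditions: HF·pyridine, pyridine, THF, 0 °C
Reagents that add atoms: none
Why: Buffered fluoride cleavage of the primary silyl ether should not add to the two acrylate-type acceptors or touch the esters.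

Step 13
Reactants: 22 (1R,3E)-6-hydroxy-1-[(2R,3R)-2-[(1Z)-2-iodoprop-1-en-1-yl]-4-methylidene-5-oxooxolan-3-yl]-3-methylhex-3-en-1-yl 2-methylprop-2-enoate
Product: 23 (1R,3E)-1-[(2R,3R)-2-[(1Z)-2-iodoprop-1-en-1-yl]-4-methylidene-5-oxooxolan-3-yl]-3-methyl-6-oxohex-3-en-1-yl 2-methylprop-2-enoate
Conditions: Dess–Martin periodinane, pyridine, CH2Cl2, 0 °C
Reagents that add atoms: none
Why: Dess–Martin oxidation under buffered conditions should give the β,γ-unsaturated aldehyde without migration of the C1=C10 alkene; it is used crude.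

Step 14
Reactants: 23 (1R,3E)-1-[(2R,3R)-2-[(1Z)-2-iodoprop-1-en-1-yl]-4-methylidene-5-oxooxolan-3-yl]-3-methyl-6-oxohex-3-en-1-yl 2-methylprop-2-enoate
Product: 24 (6S,7R,8R)-3-hydroxy-8-(2-methylprop-2-enoyloxy)germacra-1(10)E,4Z,11(13)-trien-12,6-olide (both C3 epimers)
Conditions: CrCl2 (10 equiv), NiCl2 (2 mol %), DMSO/THF, rt, 2 mM, slow addition; aq. work-up
Reagents that add atoms: none
Why: Nozaki–Hiyama–Kishi reaction: nickel-catalysed insertion into the alkenyl C–I bond, transmetalation to chromium and 1,2-addition to the aldehyde close the ten-membered ring at C3–C4 with retention of the Z geometry, the cis-fused lactone holding both chains on one face; esters and acrylates are tolerated and the C3 configuration formed here is not relied on.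

Step 15
Reactants: 24 (6S,7R,8R)-3-hydroxy-8-(2-methylprop-2-enoyloxy)germacra-1(10)E,4Z,11(13)-trien-12,6-olide (both C3 epimers)
Product: 25 (6S,7R,8R)-8-(2-methylprop-2-enoyloxy)-3-oxogermacra-1(10)E,4Z,11(13)-trien-12,6-olide
Conditions: Dess–Martin periodinane, pyridine, CH2Cl2, 0 °C to rt
Reagents that add atoms: none
Why: Dess–Martin oxidation converts both C3 epimers into one Z-enone and so erases the uncontrolled center.

Step 16
Reactants: 25 (6S,7R,8R)-8-(2-methylprop-2-enoyloxy)-3-oxogermacra-1(10)E,4Z,11(13)-trien-12,6-olide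
Product: 26 (3S,6S,7R,8R)-3-hydroxy-8-(2-methylprop-2-enoyloxy)germacra-1(10)E,4Z,11(13)-trien-12,6-olide
Conditions: (R)-2-methyl-CBS-oxazaborolidine (20 mol %), catecholborane, toluene, −78 °C; aq. work-up
Reagents that add atoms: none
Why: Corey–Bakshi–Shibata reduction: with the methyl-bearing alkenyl carbon C4 as the large and the C2 methylene as the small substituent, the (R)-oxazaborolidine should deliver hydride to the face that gives the (3S)-allylic alcohol, 1,2-selectively and without touching the esters.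

Step 17
Reactants: 26 (3S,6S,7R,8R)-3-hydroxy-8-(2-methylprop-2-enoyloxy)germacra-1(10)E,4Z,11(13)-trien-12,6-olide
Product: 27 (3S,6S,7R,8R)-3-acetoxy-8-(2-methylprop-2-enoyloxy)germacra-1(10)E,4Z,11(13)-trien-12,6-olide
Conditions: Ac2O, pyridine, DMAP (10 mol %), CH2Cl2, 0 °C
Reagents that add atoms: acetic anhydride CC(=O)OC(C)=O
Why: DMAP-catalysed acetylation of the C3 alcohol proceeds with retention.

Step 18
Reactants: 27 (3S,6S,7R,8R)-3-acetoxy-8-(2-methylprop-2-enoyloxy)germacra-1(10)E,4Z,11(13)-trien-12,6-olide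
Product: 28 (1R,3S,6S,7R,8R,10R)-3-acetoxy-1,10-epoxy-8-(2-methylprop-2-enoyloxy)germacra-4Z,11(13)-dien-12,6-olide (CNP0267696.3)
Conditions: 1,2:4,5-di-O-isopropylidene-β-D-erythro-2,3-hexodiulo-2,6-pyranose (Shi ketone from D-fructose, 30 mol %), KHSO5, K2CO3, Bu4NHSO4 (cat.), MeCN/dimethoxymethane/aq. buffer, 0 °C
Reagents that add atoms: potassium peroxymonosulfate [K+].[O-]S(=O)(=O)OO
Why: Shi epoxidation: the chiral dioxirane reacts through the spiro transition state that gives the (R,R)-type epoxide from E-trisubstituted alkenes, here (1R,10R), and as an electrophilic oxidant it should select the electron-rich C1=C10 alkene over the C4=C5 alkene flanked by two allylic oxygens and over the two electron-poor methylene groups.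

Compound list
1 | 3-bromo-1-(trimethylsilyl)prop-1-yne | C[Si](C)(C)C#CCBr | starting material
2 | ethynylmagnesium bromide | C#C[Mg]Br | starting material
3 | trimethyl(penta-1,4-diyn-1-yl)silane | C[Si](C)(C)C#CCC#C | intermediate
4 | dimethyl[(1E)-2-methyl-5-(trimethylsilyl)pent-1-en-4-yn-1-yl]alane (not isolated) | C[Al](C)/C=C(\C)CC#C[Si](C)(C)C | intermediate
5 | lithium butyl(dimethyl)[(1E)-2-methyl-5-(trimethylsilyl)pent-1-en-4-yn-1-yl]aluminate (not isolated) | [Li+].CCCC[Al-](C)(C)/C=C(\C)CC#C[Si](C)(C)C | intermediate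
6 | (3E)-4-methyl-7-(trimethylsilyl)hept-3-en-6-yn-1-ol | C[Si](C)(C)C#CC/C(C)=C/CCO | intermediate
7 | tert-butyl(dimethyl){[(3E)-4-methyl-7-(trimethylsilyl)hept-3-en-6-yn-1-yl]oxy}silane | C[Si](C)(C)C#CC/C(C)=C/CCO[Si](C)(C)C(C)(C)C | intermediate
8 | tert-butyl(dimethyl){[(3E)-4-methylhept-3-en-6-yn-1-yl]oxy}silane | C#CC/C(C)=C/CCO[Si](C)(C)C(C)(C)C | intermediate
9 | but-2-yn-1-ol | CC#CCO | starting material
10 | sodium 2,2-bis(2-methoxyethoxy)-3-methyl-2,5-dihydro-1,2-oxaluminol-2-uide, the five-membered alkenylalanate chelate (not isolated) | [Na+].CC1=CCO[Al-]1(OCCOC)OCCOC | intermediate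
11 | (2Z)-3-iodobut-2-en-1-ol | C/C(I)=C/CO | intermediate
12 | (2Z)-3-iodobut-2-enal | C/C(I)=C/C=O | intermediate
13 | dicyclohexyl[(1E,4E)-7-{[tert-butyl(dimethyl)silyl]oxy}-4-methylhepta-1,4-dien-1-yl]borane (not isolated) | CC(C)(C)[Si](C)(C)OCC/C=C(\C)C/C=C/B(C1CCCCC1)C1CCCCC1 | intermediate
14 | methyl[(1E,4E)-7-{[tert-butyl(dimethyl)silyl]oxy}-4-methylhepta-1,4-dien-1-yl]zinc (not isolated) | CC(C)(C)[Si](C)(C)OCC/C=C(\C)C/C=C/[Zn]C | intermediate
15 | (2Z,4S,5E,8E)-11-{[tert-butyl(dimethyl)silyl]oxy}-2-iodo-8-methylundeca-2,5,8-trien-4-ol | O[C@H](/C=C(/C)I)/C=C/C/C(C)=C/CCO[Si](C)(C)C(C)(C)C | intermediate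
16 | (1R,2Z)-1-[(2R,3R)-3-{(2E)-5-{[tert-butyl(dimethyl)silyl]oxy}-2-methylpent-2-en-1-yl}oxiran-2-yl]-3-iodobut-2-en-1-ol | O[C@H](/C=C(/C)I)[C@H]1O[C@@H]1C/C(C)=C/CCO[Si](C)(C)C(C)(C)C | intermediate
17 | (diethoxyphosphoryl)acetic acid | CCOP(=O)(OCC)CC(=O)O | starting material
18 | (1S,2Z)-1-[(2S,3R)-3-{(2E)-5-{[tert-butyl(dimethyl)silyl]oxy}-2-methylpent-2-en-1-yl}oxiran-2-yl]-3-iodobut-2-en-1-yl (diethoxyphosphoryl)acetate | CCOP(=O)(OCC)CC(=O)O[C@@H](/C=C(/C)I)[C@H]1O[C@@H]1C/C(C)=C/CCO[Si](C)(C)C(C)(C)C | intermediate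
19 | diethyl {(4R,5R)-4-[(1R,3E)-6-{[tert-butyl(dimethyl)silyl]oxy}-1-hydroxy-3-methylhex-3-en-1-yl]-5-[(1Z)-2-iodoprop-1-en-1-yl]-2-oxooxolan-3-yl}phosphonate (epimers at the phosphonate carbon, not isolated) | CCOP(=O)(OCC)C1C(=O)O[C@@H](/C=C(/C)I)[C@H]1[C@H](O)C/C(C)=C/CCO[Si](C)(C)C(C)(C)C | intermediate
20 | (4R,5R)-4-[(1R,3E)-6-{[tert-butyl(dimethyl)silyl]oxy}-1-hydroxy-3-methylhex-3-en-1-yl]-5-[(1Z)-2-iodoprop-1-en-1-yl]-3-methylideneoxolan-2-one | C=C1C(=O)O[C@@H](/C=C(/C)I)[C@H]1[C@H](O)C/C(C)=C/CCO[Si](C)(C)C(C)(C)C | intermediate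
21 | (1R,3E)-6-{[tert-butyl(dimethyl)silyl]oxy}-1-[(2R,3R)-2-[(1Z)-2-iodoprop-1-en-1-yl]-4-methylidene-5-oxooxolan-3-yl]-3-methylhex-3-en-1-yl 2-methylprop-2-enoate | C=C1C(=O)O[C@@H](/C=C(/C)I)[C@H]1[C@H](OC(=O)C(C)=C)C/C(C)=C/CCO[Si](C)(C)C(C)(C)C | intermediate
22 | (1R,3E)-6-hydroxy-1-[(2R,3R)-2-[(1Z)-2-iodoprop-1-en-1-yl]-4-methylidene-5-oxooxolan-3-yl]-3-methylhex-3-en-1-yl 2-methylprop-2-enoate | C=C1C(=O)O[C@@H](/C=C(/C)I)[C@H]1[C@H](OC(=O)C(C)=C)C/C(C)=C/CCO | intermediate
23 | (1R,3E)-1-[(2R,3R)-2-[(1Z)-2-iodoprop-1-en-1-yl]-4-methylidene-5-oxooxolan-3-yl]-3-methyl-6-oxohex-3-en-1-yl 2-methylprop-2-enoate | C=C1C(=O)O[C@@H](/C=C(/C)I)[C@H]1[C@H](OC(=O)C(C)=C)C/C(C)=C/CC=O | intermediate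
24 | (6S,7R,8R)-3-hydroxy-8-(2-methylprop-2-enoyloxy)germacra-1(10)E,4Z,11(13)-trien-12,6-olide (both C3 epimers) | C=C(C)C(=O)O[C@@H]1C/C(C)=C/CC(O)/C(C)=C\[C@@H]2OC(=O)C(=C)[C@@H]21 | intermediate
25 | (6S,7R,8R)-8-(2-methylprop-2-enoyloxy)-3-oxogermacra-1(10)E,4Z,11(13)-trien-12,6-olide | C=C(C)C(=O)O[C@@H]1C/C(C)=C/CC(=O)/C(C)=C\[C@@H]2OC(=O)C(=C)[C@@H]21 | intermediate
26 | (3S,6S,7R,8R)-3-hydroxy-8-(2-methylprop-2-enoyloxy)germacra-1(10)E,4Z,11(13)-trien-12,6-olide | C=C(C)C(=O)O[C@@H]1C/C(C)=C/C[C@H](O)/C(C)=C\[C@@H]2OC(=O)C(=C)[C@@H]21 | intermediate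
27 | (3S,6S,7R,8R)-3-acetoxy-8-(2-methylprop-2-enoyloxy)germacra-1(10)E,4Z,11(13)-trien-12,6-olide | C=C(C)C(=O)O[C@@H]1C/C(C)=C/C[C@H](OC(C)=O)/C(C)=C\[C@@H]2OC(=O)C(=C)[C@@H]21 | intermediate
28 | (1R,3S,6S,7R,8R,10R)-3-acetoxy-1,10-epoxy-8-(2-methylprop-2-enoyloxy)germacra-4Z,11(13)-dien-12,6-olide | C=C(C)C(=O)O[C@@H]1C[C@@]2(C)O[C@@H]2C[C@H](OC(C)=O)/C(C)=C\[C@@H]2OC(=O)C(=C)[C@@H]21 | target

Total step count: 18. Longest linear sequence: 16 steps (steps 1–4, then 7–18).

Steps most likely to fail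

Step 10 (key step). The ester-tethered phosphonate carbanion may open the epoxide too slowly, so that 6-endo opening at C8, attack of the C8 alkoxide on the lactone (translactonisation) or its oxa-Michael addition to the new methylene group compete. The fallback replaces the carbanion by a phosphine-triggered Morita–Baylis–Hillman-type alkylation, a reaction known for enone-tethered epoxides. It sets out from 16: Mitsunobu esterification with acrylic acid (PPh3, DIAD, toluene) should give, with inversion at C6, the threo acrylate ester F1. PMe3 in t-BuOH/THF then adds to the acrylate terminus (C13), the zwitterionic enolate opens the epoxide at C7 (5-exo, inversion), and loss of PMe3 on treatment with DBU restores C11=C13. The fallback comes back to the route at 20.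

Step 14. Intermolecular coupling (oligomers) and isomerisation or self-condensation of the β,γ-unsaturated aldehyde may outrun the slow ten-membered ring closure. The fallback is an acylative Stille macrocyclisation that forms the same C3–C4 bond and gives the enone directly. It sets out from 22: PdCl2(PPh3)2-catalysed exchange with Me3SnSnMe3 should give the alkenylstannane alcohol F2 with retention of geometry. Dess–Martin oxidation gives the stannyl aldehyde F3, and NaClO2/NaH2PO4/2-methylbut-2-ene the stannyl carboxylic acid F4. 1-Chloro-N,N,2-trimethylprop-1-en-1-amine converts F4 under neutral conditions into the acid chloride F5, which is cyclised at high dilution with Pd2(dba)3 and tri(2-furyl)phosphine. The fallback comes back at 25, so step 15 is then not needed.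

Step 18. The exposed face of the C1=C10 alkene in the preferred ring conformation may override the catalyst, giving poor or reversed facial selectivity. The fallback delivers the oxygen in two steps to the face opposite to that of direct epoxidation. It sets out from 27: NBS in aqueous THF forms the bromonium ion on the exposed face and water opens it at the tertiary C10, giving the bromohydrin F6. K2CO3 in MeCN then closes the epoxide by displacement of bromide at C1 with inversion. The fallback comes back at 28.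

Further compounds
F1 | step 10 | (1S,2Z)-1-[(2S,3R)-3-{(2E)-5-{[tert-butyl(dimethyl)silyl]oxy}-2-methylpent-2-en-1-yl}oxiran-2-yl]-3-iodobut-2-en-1-yl prop-2-enoate | C=CC(=O)O[C@@H](/C=C(/C)I)[C@H]1O[C@@H]1C/C(C)=C/CCO[Si](C)(C)C(C)(C)C
F2 | step 14 | (1R,3E)-6-hydroxy-3-methyl-1-{(2R,3R)-4-methylidene-5-oxo-2-[(1Z)-2-(trimethylstannyl)prop-1-en-1-yl]oxolan-3-yl}hex-3-en-1-yl 2-methylprop-2-enoate | C=C1C(=O)O[C@@H](/C=C(/C)[Sn](C)(C)C)[C@H]1[C@H](OC(=O)C(C)=C)C/C(C)=C/CCO
F3 | step 14 | (1R,3E)-3-methyl-1-{(2R,3R)-4-methylidene-5-oxo-2-[(1Z)-2-(trimethylstannyl)prop-1-en-1-yl]oxolan-3-yl}-6-oxohex-3-en-1-yl 2-methylprop-2-enoate | C=C1C(=O)O[C@@H](/C=C(/C)[Sn](C)(C)C)[C@H]1[C@H](OC(=O)C(C)=C)C/C(C)=C/CC=O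
F4 | step 14 | (3E,6R)-4-methyl-6-{(2R,3R)-4-methylidene-5-oxo-2-[(1Z)-2-(trimethylstannyl)prop-1-en-1-yl]oxolan-3-yl}-6-(2-methylprop-2-enoyloxy)hex-3-enoic acid | C=C1C(=O)O[C@@H](/C=C(/C)[Sn](C)(C)C)[C@H]1[C@H](OC(=O)C(C)=C)C/C(C)=C/CC(=O)O
F5 | step 14 | acid chloride of F4 (not isolated) | C=C1C(=O)O[C@@H](/C=C(/C)[Sn](C)(C)C)[C@H]1[C@H](OC(=O)C(C)=C)C/C(C)=C/CC(=O)Cl
F6 | step 18 | (1S,3S,6S,7R,8R,10R)-3-acetoxy-1-bromo-10-hydroxy-8-(2-methylprop-2-enoyloxy)germacra-4Z,11(13)-dien-12,6-olide | C=C(C)C(=O)O[C@@H]1C[C@@](C)(O)[C@@H](Br)C[C@H](OC(C)=O)/C(C)=C\[C@@H]2OC(=O)C(=C)[C@@H]21
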